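The numbers in the tables are simulated for substances that don't exist.

In a one-step world, every starting material lost turns up in one product, and a recipe changes the time but not the yield. This flask has two ways out: self-condensation, whose loss goes with the square of [starting material], and a drain through the intermediate to the nucleophiles, first order while they stay near their charge. Divide the first loss by the second at the start and you have the split number N. When a fraction x of the charge is left, self-condensation takes Nx over one plus Nx of the loss. Summed over the balance of starting material, the limiting reagent among the main charges, its share is one minus ln(one plus N) over N.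

all flasks: protic impurity 2.85 mM
- amber: starting material 0.057 M; first nucleophile 0.114 M; second nucleophile 0.0855 M; temperature 95 °C; run made earlier
- grey: starting material 0.080 M; first nucleophile 0.114 M; second nucleophile 0.0855 M; temperature 106 °C; run made earlier
- teal: starting material 0.13 M; first nucleophile 0.114 M; second nucleophile 0.0855 M; temperature 95 °C; run made earlier
- Wednesday's: starting material 0.057 M; first nucleophile 0.114 M (fed, over 30 h); second nucleophile 0.0855 M; temperature 100 °C; all else is in the flask from the start; the feed brings no volume worth counting; time 50 h
- Tuesday's: starting material 0.057 M; first nucleophile 0.114 M; second nucleophile 0.0855 M; temperature 100 °C; everything together at the start; time 50 h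
- Monday's: starting material 0.057 M; first nucleophile 0.114 M; second nucleophile 0.0855 M (fed, over 30 h); temperature 100 °C; all else is in the flask from the start; the feed brings no volume worth counting; time 50 h
- Friday's: starting material 0.057 M; first nucleophile 0.114 M; second nucleophile 0.0855 M (fed, over 30 h); the addition at 80 °C, then warmed to 100 °C; the feed brings no volume worth counting; time 50 h

- amber (time / h: self-condensation product / %, target / %, starting material / %): 4.00: 20.1, 1.6, 68.0; 8.00: 31.2, 3.4, 49.9; 12.0: 37.1, 3.2, 37.6; 15.0: 40.3, 5.1, 32.9; 20.0: 44.7, 6.2, 24.4; 25.0: 45.1, 7.1, 19.3; 30.0: 47.0, 6.3, 14.5
- grey (time / h: self-condensation product / %, target / %, starting material / %): 2.50: 35.2, 2.4, 52.9; 4.00: 43.1, 2.3, 41.2; 6.00: 49.1, 3.8, 29.8; 8.00: 53.4, 5.0, 23.5; 12.0: 57.3, 5.4, 15.9; 20.0: 60.4, 6.5, 8.5; 30.0: 60.9, 6.6, 4.4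
- teal (time / h: self-condensation product / %, target / %, starting material / %): 1.50: 19.5, 0.3, 75.8; 5.00: 41.3, 1.8, 47.4; 8.00: 50.9, 2.5, 34.1; 12.0: 57.8, 3.4, 25.5; 20.0: 61.5, 4.0, 14.7; 25.0: 64.1, 4.0, 12.1; 30.0: 65.3, 4.4, 9.2

(scatter of a reading: 0.5 percentage points)

- percentages count the starting material that a species holds: one self-condensation product counts as two
- steps that have been proposed: second nucleophile + intermediate -> other capture product; 2 starting material -> self-condensation product; starting material <-> intermediate; second nucleophile + protic impurity -> quenched reagent; first nucleophile + intermediate -> target

- the flask that comes out highest in amount of self-condensation product, in percent of the starting material charged; "all alike" if 1.5 percentage points covers them all (Wednesday's / Tuesday's / Monday's / Friday's / all alike)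
- amount of self-condensation product at the end, in percent of the starting material charged, Wednesday's
- amount of self-condensation product at the end, in percent of the starting material charged, Tuesday's
- amount of self-condensation product at the end, in percent of the starting material charged, Monday's
- amount of self-condensation product at the end, in percent of the starting material charged, Friday's

Read N from each run's first reading: self-condensation product over the rest of the loss, divided by the mean x. Amber gives 2.01, teal 4.72 and grey 3.87. Teal over amber is 2.35, beside a charge ratio of 2.28, so N follows the charge. Per unit charge, grey at 106 °C stands at 1.37 times amber at 95 °C. Interpolated between those two to 100 °C, Tuesday's split number, the starting loss by self-condensation over the starting loss by the drain, is 2.32, a share of 48.3%.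

One number holds while the drain keeps its size, and a feed may change that. Target takes 16.4% of amber's capture. I assume the intermediate mostly returns, so the drain follows the nucleophile present. Over the first 15.0 h, a fed charge averages a quarter of itself. Monday's N becomes 6.23, a share of 68.2%; Wednesday's becomes 2.65, a share of 51.1%. Friday's, reckoned wholly cold, gives 3.51, a share of 57.1%, and I expect its warm finish to pull that lower.

The forecast named Monday's, at 64% against 52.5% for Wednesday's, 51% for Tuesday's and 50% for Friday's, since “Feeding it therefore starves the drain”.

    second nucleophile + intermediate → other capture product (k = 8.10 L mol⁻¹ min⁻¹, Ea = 63.0 kJ mol⁻¹)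
    2 starting material → self-condensation product (k = 0.0170 L mol⁻¹ min⁻¹, Ea = 93.0 kJ mol⁻¹)
    starting material ⇌ intermediate (K = 0.00140, k = 0.00260 min⁻¹, Ea = 122 kJ mol⁻¹, ΔH = −19.0 kJ mol⁻¹)
    second nucleophile + protic impurity → quenched reagent (k = 0.140 L mol⁻¹ min⁻¹, Ea = 62.0 kJ mol⁻¹)
    first nucleophile + intermediate → target (k = 1.20 L mol⁻¹ min⁻¹, Ea = 90.0 kJ mol⁻¹)
    (constants at 100 °C)

The flasks give 64.2% for Monday's, 53.0% for Wednesday's, 50.7% for Tuesday's and 51.2% for Friday's, in the order my shares put the first three. Monday's has come to rest in self-condensation product, which reads 64.4% at 500 h, while starting material goes from 4.24% to 0% and other capture product from 20.0% to 23.3%. Friday's has not: it holds 12.1% starting material, and its self-condensation product goes from 51.2% to 52.9%.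

Monday's recipe at 125 °C carries N to 12.8, a share of 79.4%. That neighbour gives 79.5%.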